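## Retrosynthetic overview

1. Target ⇐ fluoride desilylation of its 5,7-bis(silyl) ether ⇐ Pd-catalysed carbonylative annulation of a ring-A ortho-iodophenol, CO and a ring-B aryl alkyne (pyranone ring C closed last).
2. Ring-A iodophenol ⇐ resorcinol by silylation, Ir-catalysed meta C–H borylation/oxidation and ortho-iodination.
3. Ring-B alkyne ⇐ aryl bromide ⇐ allyl-to-prenyl cross-metathesis ⇐ key ring contraction: an 8-allyl-6-bromo-2,2-dimethyl-2H-chromene becomes the trans-3-hydroxy-2-(2-hydroxypropan-2-yl)-2,3-dihydrobenzofuran by an iodane-induced 1,2-shift of the ring oxygen, which sets both stereocentres.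
4. Chromene ⇐ 2-allyl-4-bromophenol + 3-methylbut-2-enal ⇐ 4-bromophenol + allyl bromide. The prenyl group is carried as allyl through the oxidation because a trisubstituted alkene would compete for the iodane.
5. Ring order: pyran ring of the chromene, then its contraction to the dihydrofuran ring, then ring C; ring A comes preformed from resorcinol.

The enantiomer of the lactate iodane is chosen to deliver iodine to the chromene face that gives adduct 13.

## Route

Step 1
Reactants: 1 resorcinol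
Product: 2 1,3-bis(triisopropylsilyloxy)benzene
Conditions: i-Pr3SiCl (2.2 equiv), imidazole (4 equiv), DMF, rt
Reagents that add atoms: triisopropylsilyl chloride, CC(C)[Si](Cl)(C(C)C)C(C)C
Why: Standard phenol O-silylation; the bulky silyl ethers block every C–H ortho to oxygen in the next step and come off with fluoride at the end.

Step 2
Reactants: 2 1,3-bis(triisopropylsilyloxy)benzene
Product: 4 3,5-bis(triisopropylsilyloxy)phenol, via aryl pinacol boronate 3 (not isolated)
Conditions: [Ir(OMe)(cod)]2 (1.5 mol %), 4,4'-di-tert-butyl-2,2'-bipyridine (3 mol %), B2pin2 (1.0 equiv), hexane, 80 °C; evaporate; then KHSO5 (as Oxone, 1.1 equiv), acetone/H2O, rt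
Reagents that add atoms: potassium peroxymonosulfate, [K+].[O-]S(=O)(=O)OO (phenol oxygen); bis(pinacolato)diboron, CC1(C)OB(OC1(C)C)B1OC(C)(C)C(C)(C)O1 (boron in intermediate 3 only)
Why: Sterically governed Ir-catalysed C–H borylation (C-5 is the only C–H not ortho to an OSi group) followed by one-pot boronate oxidation to the phenol.

Step 3
Reactants: 4 3,5-bis(triisopropylsilyloxy)phenol
Product: 5 2-iodo-3,5-bis(triisopropylsilyloxy)phenol
Conditions: N-iodosuccinimide (1.0 equiv), CH2Cl2, −20 to 0 °C, dark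
Reagents that add atoms: N-iodosuccinimide, O=C1CCC(=O)N1I
Why: Electrophilic aromatic iodination ortho to the free phenol (C-2 and C-6 are equivalent, and the para position is shielded by two flanking OSi(i-Pr)3 groups).

Step 4
Reactants: 6 4-bromophenol; 7 allyl bromide
Product: 8 2-allyl-4-bromophenol
Conditions: NaH (1.05 equiv), toluene, 0 °C to rt; then 7 (1.1 equiv), 70 °C
Reagents that add atoms: none
Why: Classical ortho C-allylation of a tight sodium phenoxide ion pair in a non-polar solvent, with the para position blocked by bromine.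

Step 5
Reactants: 8 2-allyl-4-bromophenol; 9 3-methylbut-2-enal
Product: 12 8-allyl-6-bromo-2,2-dimethyl-2H-chromene, via benzodioxaborinine 10 (not isolated), via ortho-quinone methide 11 (not isolated)
Conditions: PhB(OH)2 (1.1 equiv), AcOH (0.3 equiv), toluene, reflux, Dean–Stark
Reagents that add atoms: phenylboronic acid, OB(O)c1ccccc1 (in intermediate 10 only; released again)
Why: Boron-templated ortho-selective condensation of phenol and enal, thermal fragmentation to the ortho-quinone methide and oxa-6π electrocyclisation (phenylboronic acid chromenylation).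

Step 6
Reactants: 12 8-allyl-6-bromo-2,2-dimethyl-2H-chromene
Product: 16 (2R,3R)-7-allyl-5-bromo-2-(2-hydroxypropan-2-yl)-2,3-dihydro-1-benzofuran-3-ol, via trans-iodane adduct 13 (not isolated), via oxiranium ion 14 (not isolated), via bis(trifluoroacetate) 15 (not isolated)
Conditions: C2-symmetric ArI(OAc)2 (Ar = 2,6-bis[1-(methoxycarbonyl)ethoxy]phenyl, 1.2 equiv) of the enantiomeric series that gives 16, CF3CO2H (4 equiv), BF3·OEt2 (1.2 equiv), CH2Cl2, −78 to −40 °C; aq NaHCO3 work-up; then K2CO3 (cat.), MeOH, 0 °C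
Reagents that add atoms: trifluoroacetic acid, OC(=O)C(F)(F)F (both new oxygens); dimethyl 2,2'-{[2-(diacetoxy-λ3-iodanyl)-1,3-phenylene]bis(oxy)}dipropanoate, COC(=O)C(C)Oc1cccc(OC(C)C(=O)OC)c1I(OC(C)=O)OC(C)=O (aryliodanyl group in intermediate 13 only)
Why: Proposed new method: the BF3-activated lactate aryl-λ3-iodane (trivalent iodine) adds to one face of the electron-rich chromene C3=C4 bond and trifluoroacetate opens the iodonium at benzylic C-4 anti to iodine (13); the iodanyl hypernucleofuge at C-3 then leaves with anti-periplanar 1,2-shift of the ring oxygen from the gem-dimethyl carbon to C-3 (inversion at C-3, ring contraction, charge taken by the tertiary centre as oxiranium 14); trifluoroacetate captures the tertiary carbon (15) and methanolysis frees both hydroxyls, so anti addition plus inversion gives the trans relationship and the reagent-controlled facial choice gives (2R,3R); trifluoroacetate is chosen at C-4 because it neither participates through its carbonyl nor stabilises the cation a competing 1,2-aryl shift would need, and the isolated allyl group is far less nucleophilic than the ortho-alkoxystyrene; closest known reactions are the trivalent-iodine ring contraction of 1,2-dihydronaphthalenes by aryl shift, the enantioselective Prévost–Woodward dioxygenation of styrenes with the same lactate iodanes, and the solvolytic ring contraction of 2,2-dimethylchroman-3-yl sulfonates to 2-substituted dihydrobenzofurans.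

Step 7
Reactants: 16 (2R,3R)-7-allyl-5-bromo-2-(2-hydroxypropan-2-yl)-2,3-dihydro-1-benzofuran-3-ol; 17 2-methylbut-2-ene
Product: 18 (2R,3R)-5-bromo-2-(2-hydroxypropan-2-yl)-7-(3-methylbut-2-enyl)-2,3-dihydro-1-benzofuran-3-ol
Conditions: second-generation Grubbs catalyst RuCl2(=CHPh)(PCy3)(H2IMes) (5 mol %), 17 (excess, co-solvent), CH2Cl2, 40 °C
Reagents that add atoms: none
Why: Olefin cross-metathesis of a terminal allyl group with 2-methylbut-2-ene is a reliable allyl-to-prenyl conversion that tolerates free hydroxyls and the aryl bromide and leaves both stereocentres untouched.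

Step 8
Reactants: 18 (2R,3R)-5-bromo-2-(2-hydroxypropan-2-yl)-7-(3-methylbut-2-enyl)-2,3-dihydro-1-benzofuran-3-ol; 19 ethynyltrimethylsilane
Product: 21 (2R,3R)-5-ethynyl-2-(2-hydroxypropan-2-yl)-7-(3-methylbut-2-enyl)-2,3-dihydro-1-benzofuran-3-ol, via silylalkyne 20 (not isolated)
Conditions: PdCl2(PhCN)2 (3 mol %), P(t-Bu)3·HBF4 (6 mol %), CuI (2 mol %), i-Pr2NH (2 equiv), dioxane, rt; then K2CO3 (cat.), MeOH, rt
Reagents that add atoms: none
Why: Room-temperature Sonogashira coupling of an electron-rich aryl bromide (bulky trialkylphosphine conditions, free alcohols tolerated) followed by base-catalysed methanolysis of the C–Si bond.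

Step 9
Reactants: 5 2-iodo-3,5-bis(triisopropylsilyloxy)phenol; 21 (2R,3R)-5-ethynyl-2-(2-hydroxypropan-2-yl)-7-(3-methylbut-2-enyl)-2,3-dihydro-1-benzofuran-3-ol; 22 carbon monoxide
Product: 25 2-[(2R,3R)-3-hydroxy-2-(2-hydroxypropan-2-yl)-7-(3-methylbut-2-enyl)-2,3-dihydro-1-benzofuran-5-yl]-5,7-bis(triisopropylsilyloxy)-4H-chromen-4-one, via ynone 23 (not isolated), via enaminone 24 (not isolated)
Conditions: PdCl2(PPh3)2 (5 mol %), Et2NH (5 equiv), DMF, CO (1 atm), 50 °C
Reagents that add atoms: diethylamine, CCNCC (in intermediate 24 only; released again)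
Why: Carbonylative Sonogashira coupling gives the ortho-hydroxyaryl ynone, the secondary amine adds to it and the phenol oxygen closes the six-membered ring by addition–elimination (flavone rather than aurone), with no stereocentre involved.

Step 10
Reactants: 25 2-[(2R,3R)-3-hydroxy-2-(2-hydroxypropan-2-yl)-7-(3-methylbut-2-enyl)-2,3-dihydro-1-benzofuran-5-yl]-5,7-bis(triisopropylsilyloxy)-4H-chromen-4-one
Product: 26 5,7-dihydroxy-2-[(2R,3R)-3-hydroxy-2-(2-hydroxypropan-2-yl)-7-(3-methylbut-2-enyl)-2,3-dihydro-1-benzofuran-5-yl]-4H-chromen-4-one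
Conditions: Bu4NF (2.2 equiv), AcOH (2.2 equiv), THF, 0 °C
Reagents that add atoms: none
Why: Buffered fluoride cleavage of the aryl silyl ethers avoids acid, so the ionisable benzylic alcohol, the tertiary alcohol and the prenyl group survive.

## Compound list

1 | resorcinol | Oc1cccc(O)c1 | starting material
2 | 1,3-bis(triisopropylsilyloxy)benzene | CC(C)[Si](Oc1cccc(O[Si](C(C)C)(C(C)C)C(C)C)c1)(C(C)C)C(C)C | intermediate
3 | 2-[3,5-bis(triisopropylsilyloxy)phenyl]-4,4,5,5-tetramethyl-1,3,2-dioxaborolane | CC(C)[Si](Oc1cc(B2OC(C)(C)C(C)(C)O2)cc(O[Si](C(C)C)(C(C)C)C(C)C)c1)(C(C)C)C(C)C | intermediate (not isolated)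
4 | 3,5-bis(triisopropylsilyloxy)phenol | CC(C)[Si](Oc1cc(O)cc(O[Si](C(C)C)(C(C)C)C(C)C)c1)(C(C)C)C(C)C | intermediate
5 | 2-iodo-3,5-bis(triisopropylsilyloxy)phenol | Oc1cc(O[Si](C(C)C)(C(C)C)C(C)C)cc(O[Si](C(C)C)(C(C)C)C(C)C)c1I | intermediate
6 | 4-bromophenol | Oc1ccc(Br)cc1 | starting material
7 | allyl bromide | C=CCBr | starting material
8 | 2-allyl-4-bromophenol | Oc1ccc(Br)cc1CC=C | intermediate
9 | 3-methylbut-2-enal | CC(C)=CC=O | starting material
10 | 8-allyl-6-bromo-4-(2-methylprop-1-enyl)-2-phenyl-4H-1,3,2-benzodioxaborinine (racemic) | CC(C)=CC1OB(c2ccccc2)Oc2c(CC=C)cc(Br)cc21 | intermediate (not isolated)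
11 | (6Z)-2-allyl-4-bromo-6-(3-methylbut-2-enylidene)cyclohexa-2,4-dienone | CC(C)=C/C=C1\C(=O)C(CC=C)=CC(Br)=C1 | intermediate (not isolated)
12 | 8-allyl-6-bromo-2,2-dimethyl-2H-chromene | CC1(C)C=Cc2cc(Br)cc(CC=C)c2O1 | intermediate
13 | [(3S,4R)-8-allyl-6-bromo-2,2-dimethyl-4-(trifluoroacetoxy)chroman-3-yl]{2,6-bis[1-(methoxycarbonyl)ethoxy]phenyl}(trifluoroacetoxy)-λ3-iodane (hand of the lactate arms not drawn, here or in the step 6 reagent) | CC1(C)Oc2c(CC=C)cc(Br)cc2[C@@H](OC(=O)C(F)(F)F)[C@@H]1I(OC(=O)C(F)(F)F)c1c(OC(C)C(=O)OC)cccc1OC(C)C(=O)OC | intermediate (not isolated)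
14 | aryl-bridged oxiranium cation: ring oxygen bonded to C-2, to the CMe2 carbon and to the arene; (2R,3R)-3-trifluoroacetoxy-7-allyl-5-bromo-2,3-dihydrobenzofuran core | C=CCc1cc(Br)cc2[C@@H](OC(=O)C(F)(F)F)[C@@H]3C(C)(C)[O+]3c12 | intermediate (not isolated)
15 | (2R,3R)-7-allyl-5-bromo-2-[2-(trifluoroacetoxy)propan-2-yl]-2,3-dihydro-1-benzofuran-3-yl trifluoroacetate | C=CCc1cc(Br)cc2c1O[C@@H](C(C)(C)OC(=O)C(F)(F)F)[C@@H]2OC(=O)C(F)(F)F | intermediate (not isolated)
16 | (2R,3R)-7-allyl-5-bromo-2-(2-hydroxypropan-2-yl)-2,3-dihydro-1-benzofuran-3-ol (trans) | C=CCc1cc(Br)cc2c1O[C@@H](C(C)(C)O)[C@@H]2O | intermediate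
17 | 2-methylbut-2-ene | CC=C(C)C | starting material
18 | (2R,3R)-5-bromo-2-(2-hydroxypropan-2-yl)-7-(3-methylbut-2-enyl)-2,3-dihydro-1-benzofuran-3-ol | CC(C)=CCc1cc(Br)cc2c1O[C@@H](C(C)(C)O)[C@@H]2O | intermediate
19 | ethynyltrimethylsilane | C#C[Si](C)(C)C | starting material
20 | (2R,3R)-2-(2-hydroxypropan-2-yl)-7-(3-methylbut-2-enyl)-5-[(trimethylsilyl)ethynyl]-2,3-dihydro-1-benzofuran-3-ol | CC(C)=CCc1cc(C#C[Si](C)(C)C)cc2c1O[C@@H](C(C)(C)O)[C@@H]2O | intermediate (not isolated)
21 | (2R,3R)-5-ethynyl-2-(2-hydroxypropan-2-yl)-7-(3-methylbut-2-enyl)-2,3-dihydro-1-benzofuran-3-ol | CC(C)=CCc1cc(C#C)cc2c1O[C@@H](C(C)(C)O)[C@@H]2O | intermediate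
22 | carbon monoxide | [C-]#[O+] | starting material
23 | 1-[2-hydroxy-4,6-bis(triisopropylsilyloxy)phenyl]-3-[(2R,3R)-3-hydroxy-2-(2-hydroxypropan-2-yl)-7-(3-methylbut-2-enyl)-2,3-dihydro-1-benzofuran-5-yl]prop-2-yn-1-one | CC(C)=CCc1cc(C#CC(=O)c3c(O)cc(O[Si](C(C)C)(C(C)C)C(C)C)cc3O[Si](C(C)C)(C(C)C)C(C)C)cc2c1O[C@@H](C(C)(C)O)[C@@H]2O | intermediate (not isolated)
24 | (E)-3-(diethylamino) enone adduct of 23 (E isomer drawn; E/Z mixture possible) | CC(C)=CCc1cc(/C(N(CC)CC)=C\C(=O)c3c(O)cc(O[Si](C(C)C)(C(C)C)C(C)C)cc3O[Si](C(C)C)(C(C)C)C(C)C)cc2c1O[C@@H](C(C)(C)O)[C@@H]2O | intermediate (not isolated)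
25 | 2-[(2R,3R)-3-hydroxy-2-(2-hydroxypropan-2-yl)-7-(3-methylbut-2-enyl)-2,3-dihydro-1-benzofuran-5-yl]-5,7-bis(triisopropylsilyloxy)-4H-chromen-4-one | CC(C)=CCc1cc(-c3cc(=O)c4c(O[Si](C(C)C)(C(C)C)C(C)C)cc(O[Si](C(C)C)(C(C)C)C(C)C)cc4o3)cc2c1O[C@@H](C(C)(C)O)[C@@H]2O | intermediate
26 | 5,7-dihydroxy-2-[(2R,3R)-3-hydroxy-2-(2-hydroxypropan-2-yl)-7-(3-methylbut-2-enyl)-2,3-dihydro-1-benzofuran-5-yl]-4H-chromen-4-one (CNP0172554.2) | CC(C)=CCc1cc(-c2cc(=O)c3c(O)cc(O)cc3o2)cc2c1O[C@@H](C(C)(C)O)[C@@H]2O | target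

## Step count and risk

Total step count: 10.
Longest linear sequence: 7 steps (steps 4 to 10, from 4-bromophenol); the ring-A branch (steps 1 to 3) joins at step 9.

**Step 6 (new iodane-mediated ring contraction).** The main dangers are a competing 1,2-aryl shift, participation by the C-4 ester, aromatisation of the benzylic ester, and insufficient enantioselectivity. The fallback uses known chemistry only; it sets out from 12 and comes back at 16. Epoxidation of 12 with NaOCl and Jacobsen's [(S,S)-N,N'-bis(3,5-di-tert-butylsalicylidene)-1,2-cyclohexanediaminato]manganese chloride (trivalent manganese) is selective for the conjugated cis-alkene and gives (3S,4S)-8-allyl-6-bromo-3,4-epoxy-2,2-dimethylchromane F1. Aqueous NaOH in dioxane opens F1 at benzylic C-4 with inversion to (3S,4R)-8-allyl-6-bromo-2,2-dimethylchromane-3,4-diol F2. Trichloroacetyl chloride and pyridine at −40 °C acylate only the unhindered benzylic hydroxyl, giving (3S,4R)-8-allyl-6-bromo-3-hydroxy-2,2-dimethylchroman-4-yl trichloroacetate F3. MsCl and Et3N convert F3 into (3S,4R)-8-allyl-6-bromo-2,2-dimethyl-3-(methylsulfonyloxy)chroman-4-yl trichloroacetate F4. Buffered solvolysis of F4 (2,6-lutidine, aqueous hexafluoroisopropanol, 50 °C) brings about the same oxygen 1,2-shift with water capture, giving (2R,3R)-7-allyl-5-bromo-2-(2-hydroxypropan-2-yl)-2,3-dihydro-1-benzofuran-3-yl trichloroacetate F5. K2CO3 in MeOH then gives 16.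

**Step 9 (carbonylative annulation).** The aryl iodide is electron-rich and flanked by two ortho substituents, so direct non-carbonylative coupling to a benzofuran or aurone formation may compete. The fallback builds the ynone by acetylide addition and oxidation instead of carbonylation; it sets out from 4 and 21 and comes back at 26. Phenol 4 is ortho-formylated (MgCl2, Et3N, paraformaldehyde, MeCN, reflux) to 2-hydroxy-4,6-bis(triisopropylsilyloxy)benzaldehyde F6. Alkyne 21 is silylated (Et3SiOTf, 2,6-lutidine) to (2R,3R)-5-ethynyl-7-(3-methylbut-2-enyl)-3-(triethylsilyloxy)-2-[2-(triethylsilyloxy)propan-2-yl]-2,3-dihydro-1-benzofuran F7. The lithium acetylide of F7 (n-BuLi, THF, −78 °C) adds to the lithium phenoxide of F6 (made with LiN(SiMe3)2) to give the propargylic alcohol F8 as carbinol epimers. MnO2 oxidises F8 to the bis(triethylsilyl) ynone F9, and Et2NH in EtOH closes the pyranone to the tetrasilylated flavone F10. Bu4NF/AcOH as in step 10 removes all four silyl groups and gives 26.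

**Step 5 (one-step chromenylation).** The phenol is electron-poor and ortho-substituted, so the boron-templated condensation may be slow. The fallback sets out from 8 and comes back at 12. Phenol 8 is O-alkylated with 3-chloro-3-methylbut-1-yne (DBU, CuCl2 cat., MeCN, 0 °C) to 2-allyl-4-bromo-1-[(2-methylbut-3-yn-2-yl)oxy]benzene F11. Heating F11 in N,N-diethylaniline at 190 °C (propargyl Claisen rearrangement, 1,5-hydrogen shift, electrocyclisation) gives 12.

## Further compounds

F1 | step 6 | (3S,4S)-8-allyl-6-bromo-3,4-epoxy-2,2-dimethylchromane | C=CCc1cc(Br)cc2c1OC(C)(C)[C@H]1O[C@@H]21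
F2 | step 6 | (3S,4R)-8-allyl-6-bromo-2,2-dimethylchromane-3,4-diol | CC1(C)Oc2c(CC=C)cc(Br)cc2[C@@H](O)[C@@H]1O
F3 | step 6 | (3S,4R)-8-allyl-6-bromo-3-hydroxy-2,2-dimethylchroman-4-yl trichloroacetate | CC1(C)Oc2c(CC=C)cc(Br)cc2[C@@H](OC(=O)C(Cl)(Cl)Cl)[C@@H]1O
F4 | step 6 | (3S,4R)-8-allyl-6-bromo-2,2-dimethyl-3-(methylsulfonyloxy)chroman-4-yl trichloroacetate | CC1(C)Oc2c(CC=C)cc(Br)cc2[C@@H](OC(=O)C(Cl)(Cl)Cl)[C@@H]1OS(C)(=O)=O
F5 | step 6 | (2R,3R)-7-allyl-5-bromo-2-(2-hydroxypropan-2-yl)-2,3-dihydro-1-benzofuran-3-yl trichloroacetate | C=CCc1cc(Br)cc2c1O[C@@H](C(C)(C)O)[C@@H]2OC(=O)C(Cl)(Cl)Cl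
F6 | step 9 | 2-hydroxy-4,6-bis(triisopropylsilyloxy)benzaldehyde | O=Cc1c(O)cc(O[Si](C(C)C)(C(C)C)C(C)C)cc1O[Si](C(C)C)(C(C)C)C(C)C
F7 | step 9 | (2R,3R)-5-ethynyl-7-(3-methylbut-2-enyl)-3-(triethylsilyloxy)-2-[2-(triethylsilyloxy)propan-2-yl]-2,3-dihydro-1-benzofuran | CC(C)=CCc1cc(C#C)cc2c1O[C@@H](C(C)(C)O[Si](CC)(CC)CC)[C@@H]2O[Si](CC)(CC)CC
F8 | step 9 | propargylic alcohol from F6 and F7 (carbinol epimers) | CC(C)=CCc1cc(C#CC(O)c3c(O)cc(O[Si](C(C)C)(C(C)C)C(C)C)cc3O[Si](C(C)C)(C(C)C)C(C)C)cc2c1O[C@@H](C(C)(C)O[Si](CC)(CC)CC)[C@@H]2O[Si](CC)(CC)CC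
F9 | step 9 | bis(triethylsilyl) ynone | CC(C)=CCc1cc(C#CC(=O)c3c(O)cc(O[Si](C(C)C)(C(C)C)C(C)C)cc3O[Si](C(C)C)(C(C)C)C(C)C)cc2c1O[C@@H](C(C)(C)O[Si](CC)(CC)CC)[C@@H]2O[Si](CC)(CC)CC
F10 | step 9 | tetrasilylated flavone (bis(triethylsilyl) ether of 25) | CC(C)=CCc1cc(-c3cc(=O)c4c(O[Si](C(C)C)(C(C)C)C(C)C)cc(O[Si](C(C)C)(C(C)C)C(C)C)cc4o3)cc2c1O[C@@H](C(C)(C)O[Si](CC)(CC)CC)[C@@H]2O[Si](CC)(CC)CC
F11 | step 5 | 2-allyl-4-bromo-1-[(2-methylbut-3-yn-2-yl)oxy]benzene | C=CCc1cc(Br)ccc1OC(C)(C)C#C
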